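Percent of the starting material charged is the unit of what is asked, and that unit hides a limit: product is counted against one charge while the other charge has to pay for it.

| setting | epsilon | delta | theta | eta | south | east | south-east | north-east |
|---|---|---|---|---|---|---|---|---|
| starting material | 1.5 M | 1.5 M | 1.5 M | 1.1 M | 1.5 M | 1.0 M | 3.0 M | 0.80 M |
| reagent | 1.58 M | 1.58 M | 1.58 M | 1.58 M | 1.58 M | 1.58 M | 1.58 M | 2.50 M |
| free catalyst | 2.1 mM | 7.2 mM | 31 mM | 7.5 mM | 7.5 mM | 7.5 mM | 30 mM | 2.0 mM |
| remark | run made earlier | run made earlier | run made earlier | run made earlier |  |  |  |  |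
| time |  |  |  |  | 50 min | 50 min | 50 min | 50 min |

| run | time / min | product / % | starting material / % |
|---|---|---|---|
| epsilon | 6.00 | 1.6 | 97.7 |
| epsilon | 20.0 | 6.1 | 95.0 |
| epsilon | 30.0 | 7.7 | 91.8 |
| epsilon | 50.0 | 11.6 | 88.3 |
| delta | 6.00 | 5.8 | 93.3 |
| delta | 20.0 | 18.9 | 81.6 |
| delta | 30.0 | 24.6 | 74.5 |
| delta | 50.0 | 35.5 | 64.6 |
| theta | 6.00 | 24.4 | 74.5 |
| theta | 20.0 | 59.3 | 39.7 |
| theta | 30.0 | 72.8 | 26.5 |
| theta | 50.0 | 85.9 | 13.1 |
| eta | 12.0 | 15.8 | 84.6 |
| eta | 25.0 | 27.4 | 72.2 |
| eta | 40.0 | 37.1 | 62.3 |
| eta | 50.0 | 42.0 | 56.7 |

(standard deviation of a reading: 0.3 percentage points)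

- ranking by amount of product, in percent of the starting material charged, from high to low, at 50 min (south / east / south-east / north-east)
- the amount of product, in percent of the starting material charged of the flask you put first, at 50 min
- the amount of product, in percent of the starting material charged of the flask you put last, at 50 min

- a reading or a percentage of product counts all its forms, free or not

At 50.0 min, theta holds 85.9 % product, which is 1.29 M made from 1.58 M of reagent. Two reagent per product would have needed 2.58 M, more than theta was charged. So if the reagent enters the product, I take it to enter one for one, and apart from any reagent held on the catalyst I write the balance c(reagent) = charged c(reagent) − c(product).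

Reading down the recipes, c(reagent)/c(starting material) is 1.05 in south, 1.58 in east, 3.12 in north-east and 0.527 in south-east. By that balance, south-east cannot pass 52.7 %, the ceiling: the most product, in percent of the starting material charged, that the charge of the limiting reagent can pay for.

Theta has the same reagent charge and nearly the same catalyst charge, 31 mM against 30 mM. Its 1.29 M of product over the 3.0 M of south-east is 43.0 %, so my estimate puts south-east between 43.0 % and 52.7 %.

The forecast gives south-east > east > south > north-east, with top 68 % (62 % to 74 %) and low 17.5 % (15 % to 24 %). Its grounds on the reagent are “reagent order is about zero, though this is inferred only”. Here it differs from my reckoning: even its low end for the top stands above the ceiling.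

The flasks give south-east 49.8 %, east 44.4 %, south 36.6 % and north-east 16.9 %, which is south-east > east > south > north-east.

    starting material + free catalyst → catalyst intermediate A (k = 0.130 L mol⁻¹ s⁻¹)
    reagent + catalyst intermediate A → catalyst intermediate B (k = 0.0480 L mol⁻¹ s⁻¹)
    catalyst intermediate B → free catalyst + product (k = 0.140 s⁻¹)
    free catalyst + product ⇌ idle complex, settled at all times (K = 0.690 L mol⁻¹)
    free catalyst → spent catalyst (k = 9.40 × 10⁻⁴ s⁻¹)

South-east stands under its ceiling, with 5.36 % of its reagent left at 50.0 min, that is c(reagent) = 0.0847 M. Against that reagent, catalyst intermediate A has a half-life of 2.84 min, longer than the 0.083 min of catalyst intermediate B, and south-east holds 77.4 % of its catalyst as catalyst intermediate A, the resting state, and 2.26 % as catalyst intermediate B. At 500 min, south-east reaches 52.7 % against the ceiling of 52.7 %, with reagent at 0 %. North-east, at a ratio of 3.12, stands at 24.2 % at 500 min, with 92.3 % of its reagent left and spent catalyst at >99.9 %.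

Readings and results are simulated for substances that don't exist; scatter was added.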